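**Retrosynthetic overview**
- The two bonds of the CH2 bridge, the 2-pyranone ring and the 2H-pyran ring are all disconnected in one move: target ⇒ 1,1-dimethylpropargyl ether of phlorisobutyrophenone + acyclic methyl 4-methyl-3,5-dioxoheptanoate + formaldehyde.
- Ring order: the benzene ring is bought (phloroglucinol); the pyranone ring (lactonisation of the diketo ester) and the pyran ring (propargyl Claisen / 1,5-H shift / oxa-6π) are both closed in the last flask.
- Aryl propargyl ether ⇐ selective 4-O-alkylation of 2-methyl-1-(2,4,6-trihydroxyphenyl)propan-1-one ⇐ Friedel–Crafts acylation of phloroglucinol.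
- Diketo ester ⇐ γ-acylation of the dianion of methyl 3-oxopentanoate with N-methoxy-N-methylpropanamide.

Assumption: the target has no stereocentre and no stereogenic double bond (its only non-aromatic C=C is the ring alkene of the chromene), so it is a single achiral compound and no stereocontrol is needed.

**Step 1**
Reactants: 1 phloroglucinol (benzene-1,3,5-triol); 2 2-methylpropanoyl chloride
Product: 3 2-methyl-1-(2,4,6-trihydroxyphenyl)propan-1-one
Conditions: AlCl3 (3.5 equiv), PhNO2, 0 → 60 °C, 3 h; then ice / 1 M HCl
Reagents that add atoms: none
Why: Friedel–Crafts C-acylation of the very electron-rich triol stops at the mono-ketone because the chelated acyl group deactivates the ring; no stereocentre is formed.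

**Step 2**
Reactants: 3 2-methyl-1-(2,4,6-trihydroxyphenyl)propan-1-one; 4 3-chloro-3-methylbut-1-yne
Product: 5 1-[2,6-dihydroxy-4-(2-methylbut-3-yn-2-yloxy)phenyl]-2-methylpropan-1-one
Conditions: 4 (1.2 equiv), K2CO3 (1.1 equiv), KI (0.2 equiv), CuI (5 mol %), acetone, N2, 50 °C, 16 h
Reagents that add atoms: none
Why: Copper-acetylide-assisted Williamson-type etherification with the tertiary propargylic chloride: one equivalent of weak base ionises only the most acidic, non-chelated 4-OH (para to the acyl group), so the ether forms there while the two hydrogen-bonded ortho-OH groups stay free, and 50 °C is far below the Claisen threshold; no stereocentre is formed.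

**Step 3**
Reactants: 6 methyl 3-oxopentanoate; 7 N-methoxy-N-methylpropanamide
Product: 9 methyl 4-methyl-3,5-dioxoheptanoate, via dilithium dianion of methyl 3-oxopentanoate 8 (not isolated)
Conditions: LiN(iPr)2 (2.2 equiv), THF, 0 °C, 30 min; then 7 (1.0 equiv), −78 → 0 °C, 2 h; then cold 1 M HCl
Reagents that add atoms: none
Why: Huckin–Weiler γ-acylation, in which the more basic terminal carbanion of the β-keto ester dianion attacks the Weinreb amide and the chelated tetrahedral adduct prevents over-addition until the acid quench; the C4 centre of 9 is racemic, enolised and disappears in step 4.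

**Step 4**
Reactants: 5 1-[2,6-dihydroxy-4-(2-methylbut-3-yn-2-yloxy)phenyl]-2-methylpropan-1-one (1.0 equiv); 9 methyl 4-methyl-3,5-dioxoheptanoate (1.1 equiv); 10 formaldehyde (as paraformaldehyde, 1.1 equiv)
Product: 14 3-{[5,7-dihydroxy-2,2-dimethyl-6-(2-methylpropanoyl)-2H-chromen-8-yl]methyl}-6-ethyl-4-hydroxy-5-methyl-2H-pyran-2-one, via 6-ethyl-4-hydroxy-5-methyl-2H-pyran-2-one 11 (not isolated), via 6-ethyl-5-methyl-3-methylidenepyran-2,4-dione 12 (not isolated), via 1-(5,7-dihydroxy-2,2-dimethyl-2H-chromen-6-yl)-2-methylpropan-1-one 13 (not isolated)
Conditions: piperidinium acetate (10 mol %), o-xylene (0.05 M), sealed tube, Ar, 140 °C, 10 h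
Reagents that add atoms: none
Why: Proposed new method: four individually known events are merged into one thermal domino — (a) the enolised β,δ-diketo ester 9 lactonises with loss of methanol (thermal, acetate-assisted 3,5-dioxo ester → 4-hydroxy-2-pyranone cyclisation) to 11, closing the pyranone ring, (b) 11 and formaldehyde give the Knoevenagel product 12, (c) ether 5 undergoes aryl propargyl ether Claisen rearrangement, 1,5-H shift and oxa-6π electrocyclisation through the non-chelated oxygen that carried the propargyl group to give 13, closing the pyran ring, and (d) the only free aromatic CH of 13 adds to 12 (Michael/Friedel–Crafts step of a carba-Betti-type three-component coupling); the order is not critical, because mono-alkylation of 5 before rearrangement (one ortho position stays free for the Claisen step) or condensation of 9 at its CH2 before lactonisation lead to the same product, and the slow release of 11 keeps pyranone homodimerisation low; the closest known reactions are the thermal chromene synthesis from aryl 1,1-dimethylpropargyl ethers and the pyranone/formaldehyde/acylphloroglucinol methylene bridging; no stereocentre is formed.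

**Compound list**
1 | phloroglucinol (benzene-1,3,5-triol) | Oc1cc(O)cc(O)c1 | starting material
2 | 2-methylpropanoyl chloride | CC(C)C(Cl)=O | starting material
3 | 2-methyl-1-(2,4,6-trihydroxyphenyl)propan-1-one | CC(C)C(=O)c1c(O)cc(O)cc1O | intermediate
4 | 3-chloro-3-methylbut-1-yne | CC(C)(Cl)C#C | starting material
5 | 1-[2,6-dihydroxy-4-(2-methylbut-3-yn-2-yloxy)phenyl]-2-methylpropan-1-one | CC(C)C(=O)c1c(O)cc(OC(C)(C)C#C)cc1O | intermediate
6 | methyl 3-oxopentanoate | CCC(=O)CC(=O)OC | starting material
7 | N-methoxy-N-methylpropanamide | CCC(=O)N(C)OC | starting material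
8 | dilithium dianion of methyl 3-oxopentanoate (bis-enolate, geometry not defined) | [Li+].[Li+].CC=C([O-])C=C([O-])OC | intermediate
9 | methyl 4-methyl-3,5-dioxoheptanoate (racemic at C4, largely enolised) | CCC(=O)C(C)C(=O)CC(=O)OC | intermediate
10 | formaldehyde (used as paraformaldehyde) | C=O | starting material
11 | 6-ethyl-4-hydroxy-5-methyl-2H-pyran-2-one | CCc1oc(=O)cc(O)c1C | intermediate
12 | 6-ethyl-5-methyl-3-methylidenepyran-2,4-dione | CCC1=C(C)C(=O)C(=C)C(=O)O1 | intermediate
13 | 1-(5,7-dihydroxy-2,2-dimethyl-2H-chromen-6-yl)-2-methylpropan-1-one | CC(C)C(=O)c1c(O)cc2OC(C)(C)C=Cc2c1O | intermediate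
14 | 3-{[5,7-dihydroxy-2,2-dimethyl-6-(2-methylpropanoyl)-2H-chromen-8-yl]methyl}-6-ethyl-4-hydroxy-5-methyl-2H-pyran-2-one (achiral) | CCc1oc(=O)c(Cc2c(O)c(C(=O)C(C)C)c(O)c3c2OC(C)(C)C=C3)c(O)c1C | target

**Step count**
Total steps: 4. Longest linear sequence: 3 (1 → 3 → 5 → 14); step 3 is a one-step side branch.

**Steps most likely to fail**

Step 4 (domino) is the riskiest. Possible failures are methylene-bridged homodimers, double alkylation of 5 before it rearranges, pyran closure onto an ortho-OH instead of the former ether oxygen (the regioisomeric chromene), and retro-Michael scrambling at 140 °C. The fallback sets out from 5 and 9 and comes back at 14, taking the domino apart. Compound 5 is heated alone (o-xylene, 140 °C) and the chromene 13 is isolated. Compound 9 is cyclised separately with 1,8-diazabicyclo[5.4.0]undec-7-ene in toluene at 80 °C to the isolated pyranone 11. Then 11 is aminomethylated with dimethyl(methylidene)ammonium iodide (CH2Cl2, rt) to 3-[(dimethylamino)methyl]-6-ethyl-4-hydroxy-5-methyl-2H-pyran-2-one F1. Warming F1 with 13 in 1,4-dioxane at 90 °C releases 12 by loss of dimethylamine, without free formaldehyde, and C8–H of 13 traps it to give 14.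

Step 2 (selective 4-O-propargylation) may give bis-ether or C-alkylated material. The fallback sets out from 3 and comes back at 13, dropping the ether altogether. Compound 3 is condensed with 3-methylbut-2-enal (ethylenediammonium diacetate 10 mol %, toluene, 110 °C; Knoevenagel condensation / oxa-6π electrocyclisation). This gives 13 directly, together with its regioisomer 1-(5,7-dihydroxy-2,2-dimethyl-2H-chromen-8-yl)-2-methylpropan-1-one F2, which is removed by chromatography. Isolated 13 then enters step 4 in place of 5, where only the Claisen event drops out and the pyranone ring still forms in the flask.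

Step 3 (dianion γ-acylation) may suffer from proton transfer or O-acylation at the secondary carbanion.

**Further compounds**
F1 | step 4 | 3-[(dimethylamino)methyl]-6-ethyl-4-hydroxy-5-methyl-2H-pyran-2-one | CCc1oc(=O)c(CN(C)C)c(O)c1C
F2 | step 2 | 1-(5,7-dihydroxy-2,2-dimethyl-2H-chromen-8-yl)-2-methylpropan-1-one | CC(C)C(=O)c1c(O)cc(O)c2C=CC(C)(C)Oc12
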